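**Assumption:** the target has no stereocentres and no stereogenic double bond (the chromene C=C is endocyclic and the prenyl alkene carries two identical methyls), so it is achiral and no enantiocontrol is needed.

## Retrosynthetic overview

1. Cut the 1,3-diketone at the CH2–C(=O) bond on the prenylphenyl side (crossed Claisen): 6-acetyl-7-hydroxy-2,2-dimethyl-2H-chromene (6) plus O-silylated methyl 4-hydroxy-3-prenylbenzoate (11).
2. Chromene 6 comes from the chroman by DDQ dehydrogenation; the acetyl group comes from Friedel–Crafts acylation of 2,2-dimethylchroman-7-ol. Acylating after ring formation fixes the linear 6-acyl-7-hydroxy pattern.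
3. The pyran ring is the only ring formed, and it is formed first, from resorcinol and a C5 allylic alcohol.
4. Ester 11 comes from methyl 4-hydroxybenzoate by ortho-C-prenylation and TIPS protection; fluoride removes the TIPS group last, avoiding acid (flavone or chroman formation).

## Route

**Step 1**
Reactants: 1 resorcinol; 2 2-methylbut-3-en-2-ol
Product: 3 2,2-dimethylchroman-7-ol
Conditions: Amberlyst-15, THF/heptane, 65 °C (2 equiv of resorcinol)
Reagents that add atoms: 2-methylbut-3-en-2-ol, CC(C)(O)C=C (supplies the C5 unit; its O leaves as water)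
Why: Acid-catalysed Friedel–Crafts prenylation at C4 of resorcinol, then Markovnikov hydroalkoxylation of the prenyl alkene by the adjacent OH, closes the 2,2-dimethylchroman; excess resorcinol suppresses bis-annulation.

**Step 2**
Reactants: 3 2,2-dimethylchroman-7-ol; 4 acetic acid
Product: 5 1-(7-hydroxy-2,2-dimethylchroman-6-yl)ethanone
Conditions: BF3·OEt2, AcOH, 90 °C; then aq NaOAc, warm (cleaves the BF2 chelate)
Reagents that add atoms: acetic acid, CC(=O)O
Why: Nencki-type Friedel–Crafts acylation goes at C6, which is ortho to the OH, para to the ring oxygen and less hindered than C8.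

**Step 3**
Reactants: 5 1-(7-hydroxy-2,2-dimethylchroman-6-yl)ethanone
Product: 6 1-(7-hydroxy-2,2-dimethyl-2H-chromen-6-yl)ethanone (eupatoriochromene)
Conditions: DDQ (1.2 equiv), benzene, reflux
Reagents that add atoms: none
Why: DDQ abstracts hydride from benzylic C4 (cation stabilised by the para 7-OH as a quinone methide) and loss of H from C3 gives the chromene. It is done before any prenylphenol is present, because DDQ would oxidatively cyclise that group.

**Step 4**
Reactants: 7 methyl 4-hydroxybenzoate; 8 prenyl bromide
Product: 9 methyl 4-hydroxy-3-(3-methylbut-2-en-1-yl)benzoate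
Conditions: NaH (1.05 equiv), toluene, 0 °C → rt; then prenyl bromide, rt → 60 °C
Reagents that add atoms: prenyl bromide, CC(C)=CCBr
Why: The tight sodium phenoxide ion pair in a non-polar solvent favours ortho-C-alkylation over O-alkylation; the para position is blocked, so only the ortho linear prenyl product forms (O-prenyl ether and diprenyl by-products are separated).

**Step 5**
Reactants: 9 methyl 4-hydroxy-3-prenylbenzoate; 10 triisopropylsilyl chloride
Product: 11 methyl 3-(3-methylbut-2-en-1-yl)-4-(triisopropylsilyloxy)benzoate
Conditions: TIPSCl, imidazole, cat. DMAP, DMF, rt → 40 °C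
Reagents that add atoms: TIPSCl, CC(C)[Si](Cl)(C(C)C)C(C)C
Why: Standard phenol silylation; the free phenol would otherwise become a phenoxide and deactivate the ester in the Claisen step, and the bulky TIPS group resists alkoxide and amide bases.

**Step 6**
Reactants: 6 eupatoriochromene; 11 TIPS-protected ester
Product: 12 1-(7-hydroxy-2,2-dimethyl-2H-chromen-6-yl)-3-[3-(3-methylbut-2-en-1-yl)-4-(triisopropylsilyloxy)phenyl]propane-1,3-dione
Conditions: LiHMDS (4 equiv), THF, −78 → −20 °C (dianion of 6); add 11, → rt (40–50 °C if sluggish); aq NH4Cl
Reagents that add atoms: none (both partners are numbered reactants; MeOH is lost)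
Why: Crossed Claisen condensation: the phenoxide–enolate dianion of the o-hydroxyacetophenone C-acylates the non-enolisable ester, and deprotonation of the product diketone drives the reaction. Chromene, prenyl and TIPS groups tolerate the base; the workup is kept non-acidic to avoid cyclodehydration to a flavone.

**Step 7**
Reactants: 12 TIPS-protected diketone
Product: 13 Glyinflanin C, 1-(7-hydroxy-2,2-dimethyl-2H-chromen-6-yl)-3-[4-hydroxy-3-(3-methylbut-2-en-1-yl)phenyl]propane-1,3-dione
Conditions: TBAF/AcOH (1:1), THF, 0 °C
Reagents that add atoms: none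
Why: Buffered fluoride cleaves the aryl silyl ether without acid, so the o-prenylphenol, chromene and 2'-hydroxy-1,3-diketone survive. The product is isolated as a keto–enol mixture.

## Compound list

1 | resorcinol | Oc1cccc(O)c1 | starting material
2 | 2-methylbut-3-en-2-ol | CC(C)(O)C=C | starting material
3 | 2,2-dimethylchroman-7-ol | CC1(C)CCc2ccc(O)cc2O1 | intermediate
4 | acetic acid | CC(=O)O | starting material (reagent)
5 | 1-(7-hydroxy-2,2-dimethylchroman-6-yl)ethanone | CC(=O)c1cc2c(cc1O)OC(C)(C)CC2 | intermediate
6 | 1-(7-hydroxy-2,2-dimethyl-2H-chromen-6-yl)ethanone | CC(=O)c1cc2c(cc1O)OC(C)(C)C=C2 | intermediate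
7 | methyl 4-hydroxybenzoate | COC(=O)c1ccc(O)cc1 | starting material
8 | prenyl bromide (1-bromo-3-methylbut-2-ene) | CC(C)=CCBr | starting material
9 | methyl 4-hydroxy-3-(3-methylbut-2-en-1-yl)benzoate | COC(=O)c1ccc(O)c(CC=C(C)C)c1 | intermediate
10 | triisopropylsilyl chloride | CC(C)[Si](Cl)(C(C)C)C(C)C | starting material (reagent)
11 | methyl 3-(3-methylbut-2-en-1-yl)-4-(triisopropylsilyloxy)benzoate | COC(=O)c1ccc(O[Si](C(C)C)(C(C)C)C(C)C)c(CC=C(C)C)c1 | intermediate
12 | TIPS-protected Glyinflanin C | CC(C)=CCc1cc(C(=O)CC(=O)c2cc3c(cc2O)OC(C)(C)C=C3)ccc1O[Si](C(C)C)(C(C)C)C(C)C | intermediate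
13 | Glyinflanin C | CC(C)=CCc1cc(C(=O)CC(=O)c2cc3c(cc2O)OC(C)(C)C=C3)ccc1O | target

## Summary

Total steps: 7. Longest linear sequence: 5 (steps 1 → 2 → 3 → 6 → 7); the ester branch is steps 4–5.

Steps most likely to fail, with fallbacks:

1. **Step 4 (direct ortho-C-prenylation).** O-alkylation and dialkylation compete and the yield is moderate. Fallback: start from methyl 4-hydroxy-3-iodobenzoate, TIPS-protect it, perform I/Mg exchange (iPrMgCl·LiCl, −30 °C) and Cu-catalysed allylation with prenyl bromide; this is regiospecific and leads directly to 11.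
2. **Step 6 (Claisen with an electron-rich ester).** Conversion may be slow, and LiOMe may partly desilylate 11. Fallback: Baker–Venkataraman sequence — saponify 11 to the acid, esterify the 7-OH of 6 (EDC/DMAP), then KOtBu/THF O→C acyl migration to 12.
3. **Step 1 (chroman annulation).** The 5-hydroxy regioisomer and bis-chroman can form. Fallback: Friedel–Crafts acylation/oxa-Michael of resorcinol with 3-methylbut-2-enoic acid (Eaton's reagent) to 7-hydroxy-2,2-dimethylchroman-4-one, then ketone deoxygenation (Clemmensen, or Et3SiH/TFA) to 3, with regiochemistry fixed by acylation para to OH.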